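In a one-step world, first order in substrate with c(acid) held, ln(substrate) would fall on one straight line, so the meeting began by asking whether the earlier runs do.

| flask | substrate | acid | scavenger | remark | time |
|---|---|---|---|---|---|
| birch | 20 mM | 0.30 mM | 20 mM (fed, over 10 min) | run made earlier |  |
| ash | 20 mM | 0.45 mM | 20 mM (fed, over 10 min) | run made earlier |  |
| flask | 20 mM | 0.600 mM | 20.0 mM (fed, over 10 min) |  | 40 min |

- birch (time / min: substrate / %, target / %): 2.50: 91, 5; 4.00: 86, 7; 6.00: 80, 9; 10.0: 72, 15; 15.0: 60, 20; 20.0: 54, 28; 30.0: 40, 36
- ash (time / min: substrate / %, target / %): 5.00: 73, 12; 10.0: 62, 21; 15.0: 49, 28; 20.0: 41, 32; 25.0: 35, 37; 30.0: 27, 41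

(standard deviation of a reading: 1.5 percentage points)

* part of the substrate that has reacted at 40 min
* pH of the solution at 40 min

- acid is the free proton; pH is minus the decimal logarithm of its molar concentration
- a reading or a percentage of target counts all its forms, free or not
- what has gone from substrate into another species counts as reacted, even if it can come back
- a reading of substrate is of its free form alone

The first speaker reported, from readings good to 1.5 percentage points, that in birch ln(substrate) fell 0.0329 min⁻¹ up to the end of the feed and 0.0294 min⁻¹ after it. The ash readings give 0.0478 min⁻¹ and then 0.0416 min⁻¹.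

The second speaker proposed solving the two ends apart and joining them at 10 min. The head, ln(charged over free substrate) at the end of the feed divided by c(acid), averaged 1080 M⁻¹ over birch and ash. The acid-scaled tail, the fall of ln(substrate) per minute after the feed divided by c(acid), a pseudo-first-order constant taken per unit of acid, averaged 1.59 M⁻¹ s⁻¹.

As minute-taker I joined the two for the flask: by my reckoning they leave 9.44% of the substrate at 40 min, so 90.6% reacted. The forecast gave 89% reacted, lower than mine, and pH 3.4, holding that “the rate is roughly first order in acid, slightly sublinear”. The meeting agreed to watch substrate at the end of the feed and again at 40 min.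

    substrate + acid → weak acid + acid + target (k = 0.928 M⁻¹ s⁻¹)
    weak acid ⇌ conjugate base + acid, settled at all times (K = 1.30 × 10⁻⁶ M)
    substrate → weak acid + target (k = 1.73 × 10⁻⁵ s⁻¹)
    substrate + weak acid ⇌ idle adduct A, settled at all times (K = 151 M⁻¹)
    weak acid + scavenger → scavenged by-product (k = 2.69 M⁻¹ s⁻¹)
    substrate + target ⇌ idle adduct B, settled at all times (K = 537 M⁻¹)

The flask gives 85.6% reacted and pH 3.22, with acid at 100% of its charge, and both forecast values stand within their margins. In the flask, substrate stands at 53.0% at 10.0 min, against 52.4% from the head. The flask's acid-scaled tail is 1.20 M⁻¹ s⁻¹, lower than the runs' 1.59 M⁻¹ s⁻¹. With the other amounts and the time held, the reacted part of the flask has moved by 5 points at 0.458 mM or 0.881 mM of acid. With 0.36 mM of acid, the same head and tail leave 24.2% of the substrate, and that neighbouring flask holds 25% unbound at 40.0 min, with 75.0% reacted.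

The numbers in the tables were computed from invented constants; the scatter is artificial.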